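The target is a 2-arylglycerol whose two CH2O arms carry different acyl groups, so the tertiary carbinol carbon is the stereocentre to be built. Both arms are traced back to the two ester carbonyls of a di-tert-butyl aryl(hydroxy)malonate. The phenol oxygen on the benzene ring, ortho to the carbinol carbon, can reach either ester carbonyl through a five-membered ring; under a chiral phosphoric acid it should acylate one diastereotopic ester only, closing the benzofuran-2(3H)-one ring and setting the quaternary centre. The arms are thereby told apart as aryl lactone and tert-butyl ester. The precursor is the malonate already carrying the benzylic (R)-2-methylbutanoate and the free phenol.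

Key step: step 4

Remark: the sense of induction of the phosphoric acid cannot be assigned in advance for a phenol nucleophile; the enantiomer that favours the (3S)-lactone would be fixed in a test run, and the route is written for it.

Step 1
Reactants: 1 3-hydroxybenzyl alcohol; 2 (R)-2-methylbutanoic acid
Product: 3 3-hydroxybenzyl (2R)-2-methylbutanoate
Conditions: PPh3, DIAD, THF, 0 °C → rt
Reagents that add atoms: none
Why: Mitsunobu esterification: the benzylic alcohol is turned into an alkoxyphosphonium ion and displaced by the carboxylate of 2, which is about five pKa units more acidic than the phenol and therefore the only pronucleophile engaged, so the phenol stays free and the α-stereocentre of the acid, which is never enolized, is retained.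

Step 2
Reactants: 4 di-tert-butyl malonate
Product: 6 di-tert-butyl 2-oxomalonate, via di-tert-butyl oxomalonate hydrate 5 (not isolated)
Conditions: NaClO2, AcOH, H2O, 20–50 °C; then toluene, Dean–Stark, reflux
Reagents that add atoms: sodium chlorite, [Na+].[O-]Cl=O
Why: Chlorite oxidation of the doubly activated methylene of a malonic diester, a known route to mesoxalates, proceeds through the enol and stops at the hydrated ketone because no α-hydrogen is left, and azeotropic drying then gives the free, strongly electrophilic keto diester.

Step 3
Reactants: 3 3-hydroxybenzyl (2R)-2-methylbutanoate; 6 di-tert-butyl 2-oxomalonate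
Product: 8 di-tert-butyl 2-hydroxy-2-(2-hydroxy-4-{[(2R)-2-methylbutanoyl]oxymethyl}phenyl)malonate, via bromomagnesium phenoxide 7 (not isolated)
Conditions: EtMgBr (1.0 equiv), Et2O/CH2Cl2, −20 °C; then 6, CH2Cl2, 0 °C → rt; aq NH4Cl
Reagents that add atoms: none
Why: Ortho-specific hydroxyalkylation of a magnesium phenoxide (a chelation-controlled Friedel–Crafts-type addition): magnesium binds the keto diester and delivers it through a cyclic transition state to the ortho carbon, the free ortho position para to the acyloxymethyl group being preferred over the one flanked by two substituents, while the phenol is deprotonated much faster than EtMgBr can add to the ester and the tert-butyl esters resist premature lactonization.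

Step 4
Reactants: 8 di-tert-butyl 2-hydroxy-2-(2-hydroxy-4-{[(2R)-2-methylbutanoyl]oxymethyl}phenyl)malonate
Product: 9 tert-butyl (3S)-3-hydroxy-6-{[(2R)-2-methylbutanoyl]oxymethyl}-2-oxo-2,3-dihydro-1-benzofuran-3-carboxylate
Conditions: 3,3'-bis(2,4,6-triisopropylphenyl)-1,1'-binaphthyl-2,2'-diyl hydrogen phosphate (10 mol%, whichever enantiomer leads to the (3S)-lactone), toluene, 30 °C
Reagents that add atoms: none
Why: Proposed new method: the phosphoric acid is expected to act bifunctionally, its P–OH hydrogen-bonding to (protonating) one tert-butyl ester carbonyl of 8 while its P=O accepts the phenol O–H, so that the phenol oxygen adds to that carbonyl and the tetrahedral intermediate collapses with loss of tert-butanol; the closest known reaction type is the chiral-phosphoric-acid-catalysed desymmetrizing lactonization of hydroxyalkyl di-tert-butyl malonates, which has been run with aliphatic alcohols on carbon-substituted malonates but not with a phenol on a hydroxymalonate. The single ring formed, the five-membered lactone O1–C2–C3–C3a–C7a fused to the benzene ring, closes in a 5-exo-trig mode. The new stereocentre C3 arises because only one of the two diastereotopic ester groups becomes the lactone carbonyl, and the choice is made by the chiral binaphthyl phosphate pocket with its 2,4,6-triisopropylphenyl walls (catalyst control), the remote (R)-2-methylbutanoate having no say. The step needs diastereotopic-group selectivity together with chemoselectivity for transesterification over acidolysis of the tert-butyl groups; the substrate provides this through the bulk of the tert-butyl esters, which makes the uncatalysed closure slow, through the ortho geometry that holds the phenol oxygen within reach of both carbonyls, and through the mild acidity of the catalyst. Once the ring has closed, the quaternary C3 has no α-hydrogen and cannot epimerize, and no second lactone can form.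

Step 5
Reactants: 9 tert-butyl (3S)-3-hydroxy-6-{[(2R)-2-methylbutanoyl]oxymethyl}-2-oxo-2,3-dihydro-1-benzofuran-3-carboxylate
Product: 10 tert-butyl (2R)-2,3-dihydroxy-2-(2-hydroxy-4-{[(2R)-2-methylbutanoyl]oxymethyl}phenyl)propanoate
Conditions: NaBH4, THF/MeOH (10:1), 0 °C; aq NH4Cl
Reagents that add atoms: none
Why: Chemoselective borohydride reduction: the aryl ester of the lactone is far more electrophilic than the tert-butyl and benzylic alkyl esters, so hydride opens the ring and reduces the resulting aldehyde to the primary alcohol without touching the quaternary centre, and doing this before the tert-butyl ester is cleaved avoids a malonic half-acid prone to decarboxylation and marks this arm as the one to carry the second 2-methylbutanoate, as the (2R) configuration of the target demands.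

Step 6
Reactants: 10 tert-butyl (2R)-2,3-dihydroxy-2-(2-hydroxy-4-{[(2R)-2-methylbutanoyl]oxymethyl}phenyl)propanoate
Product: 11 tert-butyl (2R)-2-[2-(tert-butyldimethylsilyloxy)-4-{[(2R)-2-methylbutanoyl]oxymethyl}phenyl]-2,3-dihydroxypropanoate
Conditions: TBSCl (1.05 equiv), Et3N, CH2Cl2, 0 °C → rt
Reagents that add atoms: tert-butyldimethylsilyl chloride, CC(C)(C)[Si](C)(C)Cl
Why: Chemoselective O-silylation: triethylamine activates only the phenol (pKa about 10) as its phenoxide ion pair, whereas the neopentyl-type primary alcohol and the tertiary alcohol react with TBSCl at a useful rate only under nucleophilic catalysis (imidazole, 4-(dimethylamino)pyridine), which is deliberately left out.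

Step 7
Reactants: 11 tert-butyl (2R)-2-[2-(tert-butyldimethylsilyloxy)-4-{[(2R)-2-methylbutanoyl]oxymethyl}phenyl]-2,3-dihydroxypropanoate; 2 (R)-2-methylbutanoic acid
Product: 12 tert-butyl (2R)-2-[2-(tert-butyldimethylsilyloxy)-4-{[(2R)-2-methylbutanoyl]oxymethyl}phenyl]-2-hydroxy-3-{[(2R)-2-methylbutanoyl]oxy}propanoate
Conditions: EDC·HCl, 4-(dimethylamino)pyridine (10 mol%), CH2Cl2, 0 °C → rt
Reagents that add atoms: none
Why: Steglich esterification: the carbodiimide-activated acid is passed on by 4-(dimethylamino)pyridine to the primary alcohol, the only unhindered hydroxyl left, while the tertiary α-hydroxy ester OH is too hindered to react and the near-neutral conditions do not epimerize the α-branched acyl group.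

Step 8
Reactants: 12 tert-butyl (2R)-2-[2-(tert-butyldimethylsilyloxy)-4-{[(2R)-2-methylbutanoyl]oxymethyl}phenyl]-2-hydroxy-3-{[(2R)-2-methylbutanoyl]oxy}propanoate
Product: 13 (2R)-2-[2-(tert-butyldimethylsilyloxy)-4-{[(2R)-2-methylbutanoyl]oxymethyl}phenyl]-2-hydroxy-3-{[(2R)-2-methylbutanoyl]oxy}propanoic acid
Conditions: TFA/CH2Cl2 (1:4), 0 °C → rt
Reagents that add atoms: none
Why: Acidolysis of the tert-butyl ester by alkyl–oxygen cleavage (loss of the tert-butyl cation as isobutene) spares the primary and benzylic esters and the aryl silyl ether, and the tertiary benzylic alcohol does not ionize because its cation would be flanked by a carboxyl and an acyloxymethyl group.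

Step 9
Reactants: 13 (2R)-2-[2-(tert-butyldimethylsilyloxy)-4-{[(2R)-2-methylbutanoyl]oxymethyl}phenyl]-2-hydroxy-3-{[(2R)-2-methylbutanoyl]oxy}propanoic acid
Product: 14 (2S)-2-[2-(tert-butyldimethylsilyloxy)-4-{[(2R)-2-methylbutanoyl]oxymethyl}phenyl]-2,3-dihydroxypropyl (2R)-2-methylbutanoate
Conditions: BH3·SMe2, THF, 0 °C → rt; MeOH
Reagents that add atoms: none
Why: Chemoselective borane reduction: the carboxylic acid is reduced through its acyloxyborane much faster than the alkyl esters, and the non-basic medium gives the neighbouring 2-methylbutanoate no chance to wander between the two primary oxygens, which would scramble the carbinol configuration (the descriptor changes to S only because the CIP priorities change).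

Step 10
Reactants: 14 (2S)-2-[2-(tert-butyldimethylsilyloxy)-4-{[(2R)-2-methylbutanoyl]oxymethyl}phenyl]-2,3-dihydroxypropyl (2R)-2-methylbutanoate; 15 angelic acid, (2Z)-2-methylbut-2-enoic acid
Product: 17 (2R)-2-[2-(tert-butyldimethylsilyloxy)-4-{[(2R)-2-methylbutanoyl]oxymethyl}phenyl]-2-hydroxy-3-{[(2R)-2-methylbutanoyl]oxy}propyl (2Z)-2-methylbut-2-enoate, via angelic 2,4,6-trichlorobenzoic anhydride 16 (not isolated)
Conditions: 15, 2,4,6-Cl3C6H2COCl, Et3N, toluene, rt; then 14, 4-(dimethylamino)pyridine, toluene, rt
Reagents that add atoms: none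
Why: Yamaguchi esterification: 4-(dimethylamino)pyridine attacks the mixed anhydride at the less hindered angeloyl carbonyl and the acylpyridinium ion acylates the primary alcohol at ambient temperature, conditions under which the (Z)-2-methylbut-2-enoyl group should keep its geometry and the tertiary alcohol stays unreacted.

Step 11
Reactants: 17 (2R)-2-[2-(tert-butyldimethylsilyloxy)-4-{[(2R)-2-methylbutanoyl]oxymethyl}phenyl]-2-hydroxy-3-{[(2R)-2-methylbutanoyl]oxy}propyl (2Z)-2-methylbut-2-enoate
Product: 18 (2R)-2-hydroxy-2-(2-hydroxy-4-{[(2R)-2-methylbutanoyl]oxymethyl}phenyl)-3-{[(2R)-2-methylbutanoyl]oxy}propyl (2Z)-2-methylbut-2-enoate (the target)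
Conditions: Bu4NF/AcOH (1:1), THF, 0 °C
Reagents that add atoms: none
Why: Fluoride-induced cleavage of the aryl silyl ether, driven by the strong Si–F bond and the good phenoxide leaving group, is buffered by acetic acid so that the phenoxide is protonated at once and none of the three esters is hydrolysed, transferred or isomerized.

Compound list
1 | 3-hydroxybenzyl alcohol | OCc1cccc(O)c1 | starting material
2 | (R)-2-methylbutanoic acid | OC(=O)[C@H](C)CC | starting material
3 | 3-hydroxybenzyl (2R)-2-methylbutanoate | Oc1cccc(COC(=O)[C@H](C)CC)c1 | intermediate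
4 | di-tert-butyl malonate | CC(C)(C)OC(=O)CC(=O)OC(C)(C)C | starting material
5 | di-tert-butyl 2,2-dihydroxymalonate (hydrate of 6, not isolated) | CC(C)(C)OC(=O)C(O)(O)C(=O)OC(C)(C)C | intermediate
6 | di-tert-butyl 2-oxomalonate | CC(C)(C)OC(=O)C(=O)C(=O)OC(C)(C)C | intermediate
7 | bromomagnesium 3-{[(2R)-2-methylbutanoyl]oxymethyl}phenoxide (not isolated) | Br[Mg]Oc1cccc(COC(=O)[C@H](C)CC)c1 | intermediate
8 | di-tert-butyl 2-hydroxy-2-(2-hydroxy-4-{[(2R)-2-methylbutanoyl]oxymethyl}phenyl)malonate | CC(C)(C)OC(=O)C(O)(C(=O)OC(C)(C)C)c1ccc(COC(=O)[C@H](C)CC)cc1O | intermediate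
9 | tert-butyl (3S)-3-hydroxy-6-{[(2R)-2-methylbutanoyl]oxymethyl}-2-oxo-2,3-dihydro-1-benzofuran-3-carboxylate | CC(C)(C)OC(=O)[C@]1(O)C(=O)Oc2cc(COC(=O)[C@H](C)CC)ccc21 | intermediate
10 | tert-butyl (2R)-2,3-dihydroxy-2-(2-hydroxy-4-{[(2R)-2-methylbutanoyl]oxymethyl}phenyl)propanoate | CC(C)(C)OC(=O)[C@](O)(CO)c1ccc(COC(=O)[C@H](C)CC)cc1O | intermediate
11 | tert-butyl (2R)-2-[2-(tert-butyldimethylsilyloxy)-4-{[(2R)-2-methylbutanoyl]oxymethyl}phenyl]-2,3-dihydroxypropanoate | CC(C)(C)OC(=O)[C@](O)(CO)c1ccc(COC(=O)[C@H](C)CC)cc1O[Si](C)(C)C(C)(C)C | intermediate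
12 | tert-butyl (2R)-2-[2-(tert-butyldimethylsilyloxy)-4-{[(2R)-2-methylbutanoyl]oxymethyl}phenyl]-2-hydroxy-3-{[(2R)-2-methylbutanoyl]oxy}propanoate | CC(C)(C)OC(=O)[C@](O)(COC(=O)[C@H](C)CC)c1ccc(COC(=O)[C@H](C)CC)cc1O[Si](C)(C)C(C)(C)C | intermediate
13 | (2R)-2-[2-(tert-butyldimethylsilyloxy)-4-{[(2R)-2-methylbutanoyl]oxymethyl}phenyl]-2-hydroxy-3-{[(2R)-2-methylbutanoyl]oxy}propanoic acid | OC(=O)[C@](O)(COC(=O)[C@H](C)CC)c1ccc(COC(=O)[C@H](C)CC)cc1O[Si](C)(C)C(C)(C)C | intermediate
14 | (2S)-2-[2-(tert-butyldimethylsilyloxy)-4-{[(2R)-2-methylbutanoyl]oxymethyl}phenyl]-2,3-dihydroxypropyl (2R)-2-methylbutanoate | OC[C@](O)(COC(=O)[C@H](C)CC)c1ccc(COC(=O)[C@H](C)CC)cc1O[Si](C)(C)C(C)(C)C | intermediate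
15 | angelic acid, (2Z)-2-methylbut-2-enoic acid | C/C=C(/C)C(=O)O | starting material
16 | (2Z)-2-methylbut-2-enoic 2,4,6-trichlorobenzoic anhydride (not isolated) | C/C=C(/C)C(=O)OC(=O)c1c(Cl)cc(Cl)cc1Cl | intermediate
17 | (2R)-2-[2-(tert-butyldimethylsilyloxy)-4-{[(2R)-2-methylbutanoyl]oxymethyl}phenyl]-2-hydroxy-3-{[(2R)-2-methylbutanoyl]oxy}propyl (2Z)-2-methylbut-2-enoate | C/C=C(/C)C(=O)OC[C@](O)(COC(=O)[C@H](C)CC)c1ccc(COC(=O)[C@H](C)CC)cc1O[Si](C)(C)C(C)(C)C | intermediate
18 | (2R)-2-hydroxy-2-(2-hydroxy-4-{[(2R)-2-methylbutanoyl]oxymethyl}phenyl)-3-{[(2R)-2-methylbutanoyl]oxy}propyl (2Z)-2-methylbut-2-enoate | C/C=C(/C)C(=O)OC[C@](O)(COC(=O)[C@H](C)CC)c1ccc(COC(=O)[C@H](C)CC)cc1O | target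

Total step count: 11 steps.
Longest linear sequence: 10 steps (steps 1 and 3–11 from 3-hydroxybenzyl alcohol; the branch through step 2 from di-tert-butyl malonate is equally long).

Steps most likely to fail

Step 4 (the step carrying the new-method label). The catalyst may fail to tell the two ester groups apart. Turnover may also stall because a phenol is a weaker nucleophile than the aliphatic alcohols for which this catalysis is established, which would let an unselective background closure or slow acidolysis of the tert-butyl groups compete. The fallback uses known chemistry and replaces asymmetric catalysis by resolution. Setting out from 8, the ring would be closed without selectivity by an achiral acid (diphenyl phosphate, (PhO)2P(O)OH, 10 mol%, toluene, 60 °C). This should give 9 together with its C3 epimer, tert-butyl (3R)-3-hydroxy-6-{[(2R)-2-methylbutanoyl]oxymethyl}-2-oxo-2,3-dihydro-1-benzofuran-3-carboxylate F1. Because both isomers carry the (R)-acyl group they are diastereomers, and they would be separated by preparative HPLC on a polysaccharide-based chiral stationary phase. The (3S)-isomer comes back to the route as 9.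

Step 6. Discrimination between the phenol and the primary alcohol may be incomplete, or the hindered, hydrogen-bonded phenol may react too slowly, so that silylation spreads to the primary oxygen. The fallback protects both hydroxyls and then releases one. Setting out from 10, the phenol and the primary alcohol would both be silylated (TBSCl in excess, imidazole, DMF, rt) to give tert-butyl (2R)-3-(tert-butyldimethylsilyloxy)-2-[2-(tert-butyldimethylsilyloxy)-4-{[(2R)-2-methylbutanoyl]oxymethyl}phenyl]-2-hydroxypropanoate F2. The primary alkyl silyl ether, far more acid-labile than the aryl silyl ether, would then be removed with pyridinium p-toluenesulfonate in MeOH at rt, which comes back to the route at 11.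

Step 10. The angeloyl double bond may isomerize to the tigloyl (E) geometry during activation. Because acylation of the neopentyl-type alcohol is slow, the neighbouring 2-methylbutanoyl group may also drift between the two primary oxygens under the basic conditions, which would erode the configuration of the carbinol. The fallback builds the alkene after the ester bond. Setting out from 14, the alcohol would be esterified quickly with 2-[bis(2,2,2-trifluoroethoxy)phosphoryl]propanoic acid (EDC·HCl, catalytic 4-(dimethylamino)pyridine, CH2Cl2, 0 °C). This should give (2R)-2-[2-(tert-butyldimethylsilyloxy)-4-{[(2R)-2-methylbutanoyl]oxymethyl}phenyl]-2-hydroxy-3-{[(2R)-2-methylbutanoyl]oxy}propyl 2-[bis(2,2,2-trifluoroethoxy)phosphoryl]propanoate F3, as a mixture of epimers at the phosphonate carbon. A Still–Gennari olefination with acetaldehyde (KN(SiMe3)2, 18-crown-6, THF, −78 °C) should then form the (Z)-2-methylbut-2-enoate directly, which comes back to the route at 17.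

Further compounds
F1 | step 4 | tert-butyl (3R)-3-hydroxy-6-{[(2R)-2-methylbutanoyl]oxymethyl}-2-oxo-2,3-dihydro-1-benzofuran-3-carboxylate | CC(C)(C)OC(=O)[C@@]1(O)C(=O)Oc2cc(COC(=O)[C@H](C)CC)ccc21
F2 | step 6 | tert-butyl (2R)-3-(tert-butyldimethylsilyloxy)-2-[2-(tert-butyldimethylsilyloxy)-4-{[(2R)-2-methylbutanoyl]oxymethyl}phenyl]-2-hydroxypropanoate | CC(C)(C)OC(=O)[C@](O)(CO[Si](C)(C)C(C)(C)C)c1ccc(COC(=O)[C@H](C)CC)cc1O[Si](C)(C)C(C)(C)C
F3 | step 10 | (2R)-2-[2-(tert-butyldimethylsilyloxy)-4-{[(2R)-2-methylbutanoyl]oxymethyl}phenyl]-2-hydroxy-3-{[(2R)-2-methylbutanoyl]oxy}propyl 2-[bis(2,2,2-trifluoroethoxy)phosphoryl]propanoate | CC(C(=O)OC[C@](O)(COC(=O)[C@H](C)CC)c1ccc(COC(=O)[C@H](C)CC)cc1O[Si](C)(C)C(C)(C)C)P(=O)(OCC(F)(F)F)OCC(F)(F)F
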